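**Retrosynthetic overview**
1. Target 26 is a 6,8-dioxabicyclo[3.2.2]nonan-7-one: an oxepane (O, C6, C7, C8, C9, C10, C11) whose C7 and C11 are bridged by O–C18(=O). The last ring event joins the lactone O to C7, starting from oxepane acid 24, which carries an exocyclic C7=C19H2.
2. Enabling feature: C7 and C11 are the two bridgeheads. In 24 the C18 carboxyl on C11 lies 1,4 across the oxepane (C11–O–C6–C7) over a planar C7. The bridge can therefore form on one face only, and C11 dictates C7.
3. Oxepane: the O–C11 bond comes from 7-exo opening of the C11/C18 oxirane of 21 by the C6 hydroxyl, with inversion at C11. C18H2OH is then raised to CO2H.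
4. Open chain 21: C6–C7 by Nozaki–Hiyama–Kishi coupling (14 + 19) and C10–C11 by alkenyllithium addition (10 + 5). C10/C11 are set by a Sharpless kinetic resolution. Aldehyde 5 is used twice; 2Z comes from nerol and 14Z from a Still–Gennari olefination.
5. Ring order: oxirane (temporary), then oxepane, then 1,4-dioxan-2-one together with the seven-membered lactone, both in the key step.

Key step: step 16

Remark: atoms are numbered as in geranylgeraniol. The chain runs C1 to C16, with C1 the CH2OH next to C2H= and C16 the CH2OH on C15. C17 is Me on C15, C18 the carboxyl carbon on C11, C19 the carbon on C7 and C20 Me on C3. TBDPS = tert-butyldiphenylsilyl, TBS = tert-butyldimethylsilyl.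

Step 1
Reactants: 1 ethyl acetate; 2 2,3-dibromopropene
Product: 4 ethyl 4-bromopent-4-enoate, via lithium enolate of ethyl acetate 3 (not isolated)
Conditions: LiN(i-Pr)2, THF, −78 °C; then 2, DMPU, −78 to −30 °C
Reagents that add atoms: none
Why: Ester enolate alkylation (SN2) takes place at the allylic C–Br of 2 while the vinylic C–Br stays inert; no stereocentre is formed.

Step 2
Reactants: 4 ethyl 4-bromopent-4-enoate
Product: 5 4-bromopent-4-enal
Conditions: i-Bu2AlH (1 equiv), CH2Cl2, −78 °C; aq. Rochelle salt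
Reagents that add atoms: none
Why: Partial ester reduction stops at the aluminium hemiacetal at low temperature and releases the aldehyde on work-up; the vinyl bromide is not touched.

Step 3
Reactants: 5 4-bromopent-4-enal; 6 ethyl 2-[bis(2,2,2-trifluoroethoxy)phosphoryl]propanoate
Product: 8 ethyl (2Z)-6-bromo-2-methylhepta-2,6-dienoate, via potassium phosphonate carbanion 7 (not isolated)
Conditions: KN(SiMe3)2, 18-crown-6, THF, −78 °C; then 5
Reagents that add atoms: none
Why: In the Still–Gennari olefination, fast irreversible elimination from the kinetic adduct places the ester cis to the chain, which sets the 14Z alkene.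

Step 4
Reactants: 8 ethyl (2Z)-6-bromo-2-methylhepta-2,6-dienoate
Product: 9 (2Z)-6-bromo-2-methylhepta-2,6-dien-1-ol
Conditions: i-Bu2AlH (2.3 equiv), CH2Cl2, −78 to 0 °C
Reagents that add atoms: none
Why: 1,2-Reduction of the enoate to the allylic alcohol keeps the Z geometry and leaves the vinyl bromide intact.

Step 5
Reactants: 9 (2Z)-6-bromo-2-methylhepta-2,6-dien-1-ol
Product: 10 TBDPS ether of 9
Conditions: TBDPSCl, imidazole, CH2Cl2, rt
Reagents that add atoms: tert-butyl(chloro)diphenylsilane, CC(C)(C)[Si](Cl)(c1ccccc1)c1ccccc1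
Why: Standard O-silylation gives a robust ether that also lowers the reactivity of the C14=C15 alkene.

Step 6
Reactants: 10 TBDPS ether of 9; 5 4-bromopent-4-enal
Product: 12 racemic C7–C16 allylic alcohol (10RS), via alkenyllithium 11 (not isolated)
Conditions: t-BuLi (2.1 equiv), Et2O, −78 °C; then 5, −78 °C
Reagents that add atoms: none
Why: Bromine–lithium exchange is followed by carbonyl 1,2-addition, which should outrun exchange with the vinyl bromide of 5; C10 is made racemic on purpose and resolved in step 7.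

Step 7
Reactants: 12 racemic C7–C16 allylic alcohol
Product: 13 (10S,11R)-11,18-epoxy alcohol
Conditions: Ti(Oi-Pr)4, L-(+)-DIPT, t-BuOOH (0.45 equiv), 4 Å MS, CH2Cl2, −20 °C; the unreacted (10R) alcohol is separated
Reagents that add atoms: tert-butyl hydroperoxide, CC(C)(C)OO
Why: In this Sharpless asymmetric epoxidation run as a kinetic resolution, L-(+)-DIPT lets the (10S) alcohol react fast on the face that gives the erythro (10S,11R) oxirane, and only the alkene of the allylic alcohol is activated.

Step 8
Reactants: 13 (10S,11R)-11,18-epoxy alcohol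
Product: 14 10-O-TBS ether of 13
Conditions: TBSCl, imidazole, DMAP, DMF, 35 °C
Reagents that add atoms: tert-butyl(chloro)dimethylsilane, CC(C)(C)[Si](C)(C)Cl
Why: Silylation under non-acidic conditions spares the oxirane and masks O10, which would otherwise compete for C7 in step 16.

Step 9
Reactants: 15 nerol
Product: 16 neryl TBDPS ether
Conditions: TBDPSCl, imidazole, CH2Cl2, rt
Reagents that add atoms: tert-butyl(chloro)diphenylsilane, CC(C)(C)[Si](Cl)(c1ccccc1)c1ccccc1
Why: O-Silylation; the 2Z alkene of the target is taken unchanged from nerol.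

Step 10
Reactants: 16 neryl TBDPS ether
Product: 17 6,7-epoxyneryl TBDPS ether (racemic)
Conditions: mCPBA (1 equiv), CH2Cl2, 0 °C
Reagents that add atoms: 3-chloroperoxybenzoic acid, O=C(OO)c1cccc(Cl)c1
Why: Prilezhaev epoxidation picks the more electron-rich distal alkene over the allylically oxygenated one; the new stereocentre is destroyed in step 11.

Step 11
Reactants: 17 6,7-epoxyneryl TBDPS ether
Product: 19 (4Z)-6-(TBDPS-oxy)-4-methylhex-4-enal, via vicinal diol 18 (not isolated)
Conditions: H5IO6, THF/Et2O/H2O, 0 °C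
Reagents that add atoms: none
Why: Acidic hydrolysis of the oxirane and Malaprade glycol cleavage in one flask remove the isopropylidene end as acetone and leave the C6 aldehyde.

Step 12
Reactants: 14 10-O-TBS ether of 13; 19 (4Z)-6-(TBDPS-oxy)-4-methylhex-4-enal
Product: 21 (6S,10S,11R) open-chain epoxy alcohol, via alkenylchromium dichloride 20 (not isolated)
Conditions: CrCl2 (4 equiv), NiCl2 (2 mol %), N-[2-(4-isopropyl-4,5-dihydrooxazol-2-yl)-6-methylphenyl]methanesulfonamide (the enantiomer that directs Re-face addition), Et3N, THF, rt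
Reagents that add atoms: none
Why: The ligand-controlled Nozaki–Hiyama–Kishi coupling tolerates oxirane and silyl ethers, and addition of the alkenylchromium to the Re face of 19 sets (6S).

Step 13
Reactants: 21 (6S,10S,11R) open-chain epoxy alcohol
Product: 22 (6S,10S,11S) oxepane primary alcohol
Conditions: camphorsulfonic acid (10 mol %), CH2Cl2 (2 mM), 0 °C
Reagents that add atoms: none
Why: In this acid-catalysed intramolecular epoxide opening (7-exo-tet, Markovnikov), O6 attacks the tertiary C11 from the rear, so C11 is inverted to the target arrangement and C18 is released as CH2OH.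

Step 14
Reactants: 22 oxepane primary alcohol
Product: 23 oxepane aldehyde
Conditions: Dess–Martin periodinane, CH2Cl2, rt
Reagents that add atoms: none
Why: Dess–Martin oxidation of the only free hydroxyl gives an aldehyde that has no α-hydrogen and cannot epimerise.

Step 15
Reactants: 23 oxepane aldehyde
Product: 24 (6S,10S,11R) oxepane carboxylic acid
Conditions: NaClO2, NaH2PO4, 2-methylbut-2-ene, t-BuOH/H2O, rt
Reagents that add atoms: sodium chlorite, [Na+].[O-]Cl=O
Why: Pinnick oxidation is used; the scavenger takes up HOCl so that the three alkenes of 23 are spared.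

Step 16
Reactants: 24 (6S,10S,11R) oxepane carboxylic acid
Product: 25 tris-silylated target (6S,7R,10S,11R)
Conditions: [N,N′-bis(3,5-di-tert-butylsalicylidene)-1,2-cyclohexanediaminato]cobalt (5 mol %), 1-fluoro-2,4,6-trimethylpyridinium triflate (1.5 equiv), (Me2SiH)2O (2 equiv), PhCF3, rt
Reagents that add atoms: none
Why: This is a cobalt-catalysed hydrogen-atom-transfer hydrolactonisation (radical–polar crossover hydroacyloxylation of an unactivated alkene): the cobalt hydride formed from catalyst, N-fluoropyridinium oxidant and silane delivers H to C19, the tertiary C7 radical is caught by cobalt and oxidised to a tetravalent alkylcobalt (a tertiary cation equivalent), and the C18 carboxylate, freed by the collidine released from the oxidant, displaces cobalt at C7. The closest known reaction is the lactonisation of 5-substituted hex-5-enoic acids under these conditions; 24 is the 3-oxa analogue (C18–C11–O–C6–C7=C19) held on a ring. One C–O bond closes two rings at once, the 1,4-dioxan-2-one (O, C18, C11, O, C6, C7) in a 6-exo-trig mode and the seven-membered lactone (O, C18, C11, C10, C9, C8, C7) in a 7-exo-trig mode, which turns the oxepane into the 6,8-dioxabicyclo[3.2.2]nonan-7-one and makes the C19 methyl group. The quaternary stereocentre C7 needs no reagent control, because C7 is planar when it is captured and the two-atom tether fixed on C11 reaches it only across the oxepane face that bears the carboxyl, so (11R) dictates (7R). Chemoselectivity rests on the rate order of hydrogen-atom transfer (the 1,1-disubstituted C7=C19 ahead of the trisubstituted, allylically oxygenated C2=C3 and C14=C15) and on the anionic carboxylate outrunning the neutral, hindered O10 silyl ether at C7. The near-neutral medium avoids the escape routes of a free C7 cation, namely 1,2-hydride shift from C6, attack by C2=C3 and re-ionisation of the tertiary ester.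

Step 17
Reactants: 25 tris-silylated target
Product: 26 target CNP0105745.1
Conditions: Bu4NF, AcOH, THF, rt to 40 °C
Reagents that add atoms: none
Why: Buffered fluoride desilylation removes all three silyl groups without acid, which would ionise the tertiary lactone, and without strong base, which would open it; no stereocentre is touched.

**Compound list**
1 | ethyl acetate | CCOC(C)=O | starting material
2 | 2,3-dibromopropene | C=C(Br)CBr | starting material
3 | lithium enolate of ethyl acetate | C=C([O-])OCC.[Li+] | intermediate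
4 | ethyl 4-bromopent-4-enoate | CCOC(=O)CCC(Br)=C | intermediate
5 | 4-bromopent-4-enal | O=CCCC(Br)=C | intermediate
6 | ethyl 2-[bis(2,2,2-trifluoroethoxy)phosphoryl]propanoate | CCOC(=O)C(C)P(=O)(OCC(F)(F)F)OCC(F)(F)F | starting material
7 | potassium carbanion of 6 | CCOC(=O)[C-](C)P(=O)(OCC(F)(F)F)OCC(F)(F)F.[K+] | intermediate
8 | ethyl (2Z)-6-bromo-2-methylhepta-2,6-dienoate | C/C(=C/CCC(Br)=C)C(=O)OCC | intermediate
9 | (2Z)-6-bromo-2-methylhepta-2,6-dien-1-ol | C/C(=C/CCC(Br)=C)CO | intermediate
10 | [(2Z)-6-bromo-2-methylhepta-2,6-dienyl]oxy(tert-butyl)diphenylsilane | C/C(=C/CCC(Br)=C)CO[Si](c3ccccc3)(c3ccccc3)C(C)(C)C | intermediate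
11 | alkenyllithium from 10 (Li on C11) | C/C(=C/CCC([Li])=C)CO[Si](c3ccccc3)(c3ccccc3)C(C)(C)C | intermediate
12 | (9Z)-2-bromo-11-(TBDPS-oxy)-10-methyl-6-methylideneundeca-1,9-dien-5-ol, racemic at C10 | C/C(=C/CCC(=C)C(O)CCC(Br)=C)CO[Si](c3ccccc3)(c3ccccc3)C(C)(C)C | intermediate
13 | (1S)-4-bromo-1-{(2R)-2-[(3Z)-5-(TBDPS-oxy)-4-methylpent-3-enyl]oxiran-2-yl}pent-4-en-1-ol (10S,11R) | C/C(=C/CC[C@@]1(CO1)[C@@H](O)CCC(Br)=C)CO[Si](c3ccccc3)(c3ccccc3)C(C)(C)C | intermediate
14 | 10-O-TBS ether of 13 (10S,11R) | C/C(=C/CC[C@@]1(CO1)[C@@H](O[Si](C)(C)C(C)(C)C)CCC(Br)=C)CO[Si](c3ccccc3)(c3ccccc3)C(C)(C)C | intermediate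
15 | nerol | CC(C)=CCC/C(C)=C\CO | starting material
16 | neryl TBDPS ether | CC(C)=CCC/C(C)=C\CO[Si](c3ccccc3)(c3ccccc3)C(C)(C)C | intermediate
17 | 6,7-epoxyneryl TBDPS ether, racemic | CC1(C)OC1CC/C(C)=C\CO[Si](c3ccccc3)(c3ccccc3)C(C)(C)C | intermediate
18 | 6,7-dihydroxy-6,7-dihydroneryl TBDPS ether, racemic | CC(C)(O)C(O)CC/C(C)=C\CO[Si](c3ccccc3)(c3ccccc3)C(C)(C)C | intermediate
19 | (4Z)-6-(TBDPS-oxy)-4-methylhex-4-enal | O=CCC/C(C)=C\CO[Si](c3ccccc3)(c3ccccc3)C(C)(C)C | intermediate
20 | alkenylchromium dichloride from 14 (Cr on C7) | C/C(=C/CC[C@@]1(CO1)[C@@H](O[Si](C)(C)C(C)(C)C)CCC(=C)[Cr](Cl)Cl)CO[Si](c3ccccc3)(c3ccccc3)C(C)(C)C | intermediate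
21 | open-chain (2Z,6S,10S,11R,14Z) compound: 6-OH, 7-methylidene, 10-OTBS, 11,18-oxirane, 1,16-bis-OTBDPS | C/C(=C/CC[C@@]1(CO1)[C@@H](O[Si](C)(C)C(C)(C)C)CCC(=C)[C@@H](O)CC/C(C)=C\CO[Si](c3ccccc3)(c3ccccc3)C(C)(C)C)CO[Si](c3ccccc3)(c3ccccc3)C(C)(C)C | intermediate
22 | (2S,3S,7S)-oxepan-2-ylmethanol: 3-OTBS, 6-methylidene, both Z side chains as TBDPS ethers on C2 and C7 | C/C(=C/CC[C@@]1(CO)O[C@@H](CC/C(C)=C\CO[Si](c3ccccc3)(c3ccccc3)C(C)(C)C)C(=C)CC[C@@H]1O[Si](C)(C)C(C)(C)C)CO[Si](c3ccccc3)(c3ccccc3)C(C)(C)C | intermediate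
23 | (2R,3S,7S)-oxepane-2-carbaldehyde, substituents as in 22 | C/C(=C/CC[C@@]1(C=O)O[C@@H](CC/C(C)=C\CO[Si](c3ccccc3)(c3ccccc3)C(C)(C)C)C(=C)CC[C@@H]1O[Si](C)(C)C(C)(C)C)CO[Si](c3ccccc3)(c3ccccc3)C(C)(C)C | intermediate
24 | (2R,3S,7S)-oxepane-2-carboxylic acid, substituents as in 22 (6S,10S,11R) | C/C(=C/CC[C@@]1(C(=O)O)O[C@@H](CC/C(C)=C\CO[Si](c3ccccc3)(c3ccccc3)C(C)(C)C)C(=C)CC[C@@H]1O[Si](C)(C)C(C)(C)C)CO[Si](c3ccccc3)(c3ccccc3)C(C)(C)C | intermediate
25 | 1,16-bis-O-TBDPS-10-O-TBS ether of the target (6S,7R,10S,11R) | C/C(=C/CC[C@@]12O[C@@H](CC/C(C)=C\CO[Si](c3ccccc3)(c3ccccc3)C(C)(C)C)[C@@](C)(CC[C@@H]1O[Si](C)(C)C(C)(C)C)OC2=O)CO[Si](c3ccccc3)(c3ccccc3)C(C)(C)C | intermediate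
26 | CNP0105745.1 (2Z,6S,7R,10S,11R,14Z) | C/C(=C/CC[C@@]12O[C@@H](CC/C(C)=C\CO)[C@@](C)(CC[C@@H]1O)OC2=O)CO | target

**Step count and risks**

Total step count: 17. Longest linear sequence: 14 (steps 1 to 8 and 12 to 17).

Steps most likely to fail:

**Step 16.**
- What may go wrong: the cationic C7 may be captured by the O10 silyl ether oxygen with loss of the silyl group. Other failure modes are a hydride shift from C6 to C7, plain reduction of C7=C19 by a second hydrogen-atom transfer, and slow attack on the trisubstituted alkenes.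
- Fallback: it sets out from 24 and replaces the radical entry by an ionic halonium entry. Treatment with I2 and NaHCO3 in MeCN/H2O at 0 °C (iodolactonisation by the carboxylate anion; iodonium formation at the other alkenes is reversible and unproductive) would give the iodomethyl lactone F1. Bu3SnH, Et3B and air in toluene at 0 °C (radical deiodination at high stannane concentration) would turn C19H2I into the methyl group. The fallback comes back to the route at 25.

**Step 13.**
- What may go wrong: seven-membered closure may be slower than rearrangement of the oxirane to an aldehyde by a 1,2-hydride shift, or slower than attack of the C7=C19 alkene on C11.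
- Fallback: it sets out from 12 and changes the electrophile from an oxirane to a mercurinium ion.
  - Kinetic resolution of 12 with D-(−)-DIPT would consume the (10R) alcohol as the enantiomeric epoxy alcohol F3 and leave the (10S) allylic alcohol F2.
  - TBSCl and imidazole would give the silyl ether F4.
  - The ligand-controlled Nozaki–Hiyama–Kishi coupling of step 12 with 19 would give the bis-methylidene alcohol F5.
  - Hg(OCOCF3)2 in MeNO2 followed by aqueous NaCl (intramolecular oxymercuration, Markovnikov, 7-exo-trig) would close the oxepane to the chloromercurial F6. Here C11 would rest on 1,2-induction from C10.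
  - NaBH4 under O2 in DMF (oxidative demercuration) would bring the route back at 22.

**Step 12.**
- What may go wrong: facial selectivity at the aldehyde may be poor, and activation of the alkenyl bromide may be sluggish.
- Fallback: it sets out from 14 and 19 and moves the stereocontrol from C–C bond formation to a ketone reduction. Ligand-free CrCl2/NiCl2 coupling in DMSO would give the C6-epimeric alcohols F7, and Dess–Martin periodinane would give the α-methylidene ketone F8. (R)-2-methyl-CBS-oxazaborolidine with catecholborane in toluene at −78 °C (the alkenyl group acts as the large substituent) would deliver the (6S) alcohol. The fallback comes back at 21.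

**Further compounds**
F1 | step 16 | 19-iodo derivative of 25 (iodomethyl on C7) | C/C(=C/CC[C@@]12O[C@@H](CC/C(C)=C\CO[Si](c3ccccc3)(c3ccccc3)C(C)(C)C)[C@@](CI)(CC[C@@H]1O[Si](C)(C)C(C)(C)C)OC2=O)CO[Si](c3ccccc3)(c3ccccc3)C(C)(C)C
F2 | step 13 | (10S) enantiomer of 12 | C/C(=C/CCC(=C)[C@@H](O)CCC(Br)=C)CO[Si](c3ccccc3)(c3ccccc3)C(C)(C)C
F3 | step 13 | (10R,11S) enantiomer of 13 | C/C(=C/CC[C@]1(CO1)[C@H](O)CCC(Br)=C)CO[Si](c3ccccc3)(c3ccccc3)C(C)(C)C
F4 | step 13 | 10-O-TBS ether of F2 | C/C(=C/CCC(=C)[C@@H](O[Si](C)(C)C(C)(C)C)CCC(Br)=C)CO[Si](c3ccccc3)(c3ccccc3)C(C)(C)C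
F5 | step 13 | (6S,10S) 7,11-bis-methylidene analogue of 21 | C/C(=C/CCC(=C)[C@@H](O[Si](C)(C)C(C)(C)C)CCC(=C)[C@@H](O)CC/C(C)=C\CO[Si](c3ccccc3)(c3ccccc3)C(C)(C)C)CO[Si](c3ccccc3)(c3ccccc3)C(C)(C)C
F6 | step 13 | 18-chloromercurio analogue of 22 | C/C(=C/CC[C@@]1(C[Hg]Cl)O[C@@H](CC/C(C)=C\CO[Si](c3ccccc3)(c3ccccc3)C(C)(C)C)C(=C)CC[C@@H]1O[Si](C)(C)C(C)(C)C)CO[Si](c3ccccc3)(c3ccccc3)C(C)(C)C
F7 | step 12 | 21 as a mixture of C6 epimers | C/C(=C/CC[C@@]1(CO1)[C@@H](O[Si](C)(C)C(C)(C)C)CCC(=C)C(O)CC/C(C)=C\CO[Si](c3ccccc3)(c3ccccc3)C(C)(C)C)CO[Si](c3ccccc3)(c3ccccc3)C(C)(C)C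
F8 | step 12 | 6-oxo analogue of 21 | C/C(=C/CC[C@@]1(CO1)[C@@H](O[Si](C)(C)C(C)(C)C)CCC(=C)C(=O)CC/C(C)=C\CO[Si](c3ccccc3)(c3ccccc3)C(C)(C)C)CO[Si](c3ccccc3)(c3ccccc3)C(C)(C)C
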